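**Retrosynthetic overview**
- The target is reached from the fully protected flavonol (3,3'-di-O-benzyl-5,7,4'-tri-O-MOM quercetin) by MOM removal, sulfation of O7 and O4', hydrogenolysis of the benzyl ethers and proton exchange.
- Ring C is cut at O1–C8a, C4–C4a and O1–C2: an aryne across C4a–C8a of ring A inserts into the carboxyl C–O bond of a β-methoxyacrylic acid that carries C2, C3, C4 and ring B, and the freed phenoxide displaces methoxide at C2.
- The strategy rests on O5: it sits on C5, next to the ring-fusion carbon C4a, so the C4a–C8a aryne is a 3-alkoxyaryne whose polarisation sends the oxygen nucleophile to C8a and leaves the carbanion at C4a, which is the O1/C4 pattern of the chromone.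
- The aryne precursor comes from phloroglucinol (bis-MOM ether, carbamate-directed ortho-silylation, triflation); the acid comes from 3,4-dihydroxybenzaldehyde and methyl benzyloxyacetate (aldol, oxidation, O-methylation, saponification).
- Rings A and B are bought as arenes; ring C is the only ring formed, in step 11.

Key step: step 11

Remark: the target has no stereocentre and no stereogenic double bond, so it is one achiral compound and no step needs stereocontrol; the enol ether in 17 and 18 is drawn as the E isomer, but either geometry converges in step 11.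
Remark: free aryl hydrogen sulfates hydrolyse readily, so the sulfates are carried as triethylammonium salts and the acid form is released only in the last step.

**Route**

Step 1
Reactants: 1 phloroglucinol
Product: 2 3,5-bis(methoxymethoxy)phenol
Conditions: MOMCl (2.0 equiv), i-Pr2NEt, DMF/CH2Cl2, 0 °C → rt; chromatography
Reagents that add atoms: chloromethyl methyl ether, COCCl
Why: Williamson-type O-alkylation with the oxocarbenium-like chloromethyl ether is statistical over three equivalent hydroxyls, so two equivalents should give the bis-ether as the main fraction, separable from the mono- and tris-ethers, which can be recycled.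

Step 2
Reactants: 2 3,5-bis(methoxymethoxy)phenol
Product: 3 3,5-bis(methoxymethoxy)phenyl N-isopropylcarbamate
Conditions: i-PrNCO, Et3N (cat.), CH2Cl2, rt
Reagents that add atoms: isopropyl isocyanate, CC(C)N=C=O
Why: base-catalysed addition of the phenol to the isocyanate (carbamoylation) should be clean and installs the strongest ortho-directing group on the ring.

Step 3
Reactants: 3 3,5-bis(methoxymethoxy)phenyl N-isopropylcarbamate
Product: 7 3,5-bis(methoxymethoxy)-2-(trimethylsilyl)phenyl N-isopropylcarbamate, via N-silyl carbamate 4 (not isolated), via ortho-lithiated N-silyl carbamate 5 (not isolated), via C,N-bis-silyl carbamate 6 (not isolated)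
Conditions: TMSOTf (1.0 equiv), TMEDA, Et2O, 0 °C → rt; n-BuLi, TMEDA, −78 °C; TMSCl, −78 °C → rt; aq. NH4Cl
Reagents that add atoms: chlorotrimethylsilane, C[Si](C)(C)Cl (the aryl SiMe3); trimethylsilyl trifluoromethanesulfonate, C[Si](C)(C)OS(=O)(=O)C(F)(F)F (N–SiMe3 of 4 to 6 only); n-butyllithium, [Li]CCCC (lithium of 5 only)
Why: directed ortho-metalation, in which in-situ N-silylation masks the N–H, n-BuLi/TMEDA should remove the proton flanked by the carbamate and a MOM ether (cooperative direction, two equivalent sites), TMSCl traps the aryllithium and the N–Si bond is hydrolysed on work-up.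

Step 4
Reactants: 7 3,5-bis(methoxymethoxy)-2-(trimethylsilyl)phenyl N-isopropylcarbamate
Product: 9 3,5-bis(methoxymethoxy)-2-(trimethylsilyl)phenyl trifluoromethanesulfonate, via 3,5-bis(methoxymethoxy)-2-(trimethylsilyl)phenol 8 (not isolated)
Conditions: DBU, Et2NH, MeCN, 40 °C; then PhNTf2, rt; Et3N-deactivated silica
Reagents that add atoms: N-phenylbis(trifluoromethanesulfonimide), O=S(=O)(N(c1ccccc1)S(=O)(=O)C(F)(F)F)C(F)(F)F
Why: base-induced E1cB cleavage of the N-monoalkyl carbamate to phenoxide and isopropyl isocyanate (scavenged by diethylamine as a urea), followed by O-triflation in the same flask, avoids isolating the acid-sensitive ortho-silyl phenol.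

Step 5
Reactants: 10 3,4-dihydroxybenzaldehyde
Product: 11 3-hydroxy-4-(methoxymethoxy)benzaldehyde
Conditions: MOMCl (1.05 equiv), K2CO3 (1.1 equiv), acetone, 0 °C → rt
Reagents that add atoms: chloromethyl methyl ether, COCCl
Why: regioselective Williamson etherification, since the 4-OH para to the formyl group is the more acidic and one equivalent of weak base should deliver only its phenoxide to MOMCl.

Step 6
Reactants: 11 3-hydroxy-4-(methoxymethoxy)benzaldehyde
Product: 12 3-(benzyloxy)-4-(methoxymethoxy)benzaldehyde
Conditions: BnBr, K2CO3, DMF, rt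
Reagents that add atoms: benzyl bromide, BrCc1ccccc1
Why: Williamson benzylation of the remaining phenol under standard carbonate conditions.

Step 7
Reactants: 12 3-(benzyloxy)-4-(methoxymethoxy)benzaldehyde; 13 methyl benzyloxyacetate
Product: 15 methyl 2-(benzyloxy)-3-[3-(benzyloxy)-4-(methoxymethoxy)phenyl]-3-hydroxypropanoate (racemic syn/anti mixture), via lithium enolate of methyl benzyloxyacetate 14 (not isolated)
Conditions: LDA, THF, −78 °C; 13, then 12; AcOH, −78 °C
Reagents that add atoms: lithium diisopropylamide, [Li+].CC(C)[N-]C(C)C (supplies only the lithium of intermediate 14)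
Why: aldol addition of the lithium glycolate enolate to the non-enolisable aldehyde at −78 °C, where the two new stereocentres form without control, which does not matter because both are destroyed in steps 8 and 9.

Step 8
Reactants: 15 methyl 2-(benzyloxy)-3-[3-(benzyloxy)-4-(methoxymethoxy)phenyl]-3-hydroxypropanoate
Product: 16 methyl 2-(benzyloxy)-3-[3-(benzyloxy)-4-(methoxymethoxy)phenyl]-3-oxopropanoate
Conditions: DMP, CH2Cl2, 0 °C → rt
Reagents that add atoms: none
Why: Dess–Martin oxidation of the benzylic secondary alcohol should give the β-keto ester under near-neutral conditions that leave MOM and benzyl ethers untouched.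

Step 9
Reactants: 16 methyl 2-(benzyloxy)-3-[3-(benzyloxy)-4-(methoxymethoxy)phenyl]-3-oxopropanoate
Product: 17 methyl (E)-2-(benzyloxy)-3-[3-(benzyloxy)-4-(methoxymethoxy)phenyl]-3-methoxyprop-2-enoate
Conditions: Cs2CO3, Me2SO4, DMF, 0 °C → rt
Reagents that add atoms: dimethyl sulfate, COS(=O)(=O)OC
Why: O-alkylation of the cesium enolate with a hard methylating agent in a dipolar aprotic solvent, where attack at oxygen should dominate because C-methylation would build a quaternary carbon shielded by the benzyloxy group.

Step 10
Reactants: 17 methyl (E)-2-(benzyloxy)-3-[3-(benzyloxy)-4-(methoxymethoxy)phenyl]-3-methoxyprop-2-enoate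
Product: 18 (E)-2-(benzyloxy)-3-[3-(benzyloxy)-4-(methoxymethoxy)phenyl]-3-methoxyprop-2-enoic acid
Conditions: LiOH·H2O, THF/MeOH/H2O, 50 °C; then cold 1 M HCl to pH 4
Reagents that add atoms: lithium hydroxide, [Li+].[OH-] (one carboxyl oxygen)
Why: saponification of the methyl ester, in which the enol ether is stable to base and careful cold acidification to pH 4 should leave it and the MOM ether intact.

Step 11
Reactants: 9 3,5-bis(methoxymethoxy)-2-(trimethylsilyl)phenyl trifluoromethanesulfonate; 18 (E)-2-(benzyloxy)-3-[3-(benzyloxy)-4-(methoxymethoxy)phenyl]-3-methoxyprop-2-enoic acid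
Product: 21 3-(benzyloxy)-2-[3-(benzyloxy)-4-(methoxymethoxy)phenyl]-5,7-bis(methoxymethoxy)-4H-chromen-4-one, via 3,5-bis(methoxymethoxy)benzyne 19 (not isolated), via cesium 2-acylphenoxide 20 (not isolated)
Conditions: 9 (1.6 equiv), CsF (5 equiv), THF, 125 °C, sealed tube
Reagents that add atoms: cesium fluoride, [Cs+].[F-] (supplies only the cesium of intermediate 20)
Why: Proposed new method: fluoride removes the silyl group of 9 and triflate leaves, giving aryne 19, whose C5 alkoxy group (inductive polarisation of the distorted aryne) should send the carboxylate oxygen of 18 to the remote carbon C8a (O1–C8a) and leave the aryl anion at C4a, beside the oxygen-bearing C5. That anion attacks its own ester carbonyl through a four-membered transition state (C4–C4a), and the strained adduct opens to the ortho-acyl phenoxide 20. The phenoxide then closes ring C by 6-endo-trig conjugate addition to the β-methoxy enone and expels methoxide (O1–C2, addition–elimination), so the chromone forms at the right oxidation level without an oxidant. The closest known reaction is the fluoride-mediated insertion of arynes into the C–O bond of carboxylic acids, which gives ortho-hydroxyaryl ketones and, with α,β-unsaturated and alkynoic acids, chromanones and flavones; the β-alkoxyacrylic acid partner and the terminating loss of alkoxide are the untested part. The step needs regioselective addition to the unsymmetrical aryne, which the C5 oxygen secures, and acyl capture by the C4a anion faster than its protonation or its attack at the β-carbon, which is favoured by the proton-poor medium (the acid sits as its cesium salt, the aryne is released slowly by sparingly soluble CsF) and by the tetrasubstituted, donor-deactivated β-carbon. No stereocentre is formed, and either geometry of the enol ether can reach the cyclisation because the C3–C4 bond rotates freely.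

Step 12
Reactants: 21 3-(benzyloxy)-2-[3-(benzyloxy)-4-(methoxymethoxy)phenyl]-5,7-bis(methoxymethoxy)-4H-chromen-4-one
Product: 22 3-(benzyloxy)-2-[3-(benzyloxy)-4-hydroxyphenyl]-5,7-dihydroxy-4H-chromen-4-one (3,3'-di-O-benzylquercetin)
Conditions: 3 M aq. HCl, MeOH/THF, 50 °C
Reagents that add atoms: none
Why: acid-catalysed acetal methanolysis should remove all three MOM ethers, passing the CH2 unit to methanol, while the benzyl ethers and the chromone are stable.

Step 13
Reactants: 22 3,3'-di-O-benzylquercetin
Product: 23 bis(triethylammonium) 3,3'-di-O-benzylquercetin 7,4'-disulfate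
Conditions: Et3N·SO3 (6 equiv), Et3N, DMF, 50 °C; Sephadex LH-20
Reagents that add atoms: sulfur trioxide–triethylamine complex, CC[N+](CC)(CC)S(=O)(=O)[O-]
Why: O-sulfation of phenols with an amine–sulfur trioxide complex, in which the acidic 7-OH and 4'-OH should react as phenoxides whereas the 5-OH, locked in a hydrogen bond to the C4 carbonyl, is known to resist such reagents.

Step 14
Reactants: 23 bis(triethylammonium) 3,3'-di-O-benzylquercetin 7,4'-disulfate
Product: 24 bis(triethylammonium) quercetin 7,4'-disulfate
Conditions: H2 (1 atm), 10% Pd/C, MeOH (trace Et3N), rt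
Reagents that add atoms: none
Why: hydrogenolysis of the two benzyl ethers over palladium, under which aryl sulfate salts and the chromone C2=C3 bond should not be reduced and the salt form guards against acid-catalysed loss of sulfate.

Step 15
Reactants: 24 bis(triethylammonium) quercetin 7,4'-disulfate
Product: 25 3',5-dihydroxy-4',7-bis(sulfooxy)flavonol
Conditions: Dowex 50W-X8 (H+ form), H2O/MeOH, 0 °C; filter; freeze-dry
Reagents that add atoms: none
Why: cation exchange on a sulfonic acid resin replaces triethylammonium by protons, and short cold contact followed by immediate freeze-drying should limit hydrolysis of the acid-labile aryl hydrogen sulfates.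

**Compound list**
1 | phloroglucinol | Oc1cc(O)cc(O)c1 | starting material
2 | 3,5-bis(methoxymethoxy)phenol | COCOc1cc(O)cc(OCOC)c1 | intermediate
3 | 3,5-bis(methoxymethoxy)phenyl N-isopropylcarbamate | CC(C)NC(=O)Oc1cc(OCOC)cc(OCOC)c1 | intermediate
4 | 3,5-bis(methoxymethoxy)phenyl N-isopropyl-N-(trimethylsilyl)carbamate | CC(C)N(C(=O)Oc1cc(OCOC)cc(OCOC)c1)[Si](C)(C)C | intermediate (not isolated)
5 | 2-lithio-3,5-bis(methoxymethoxy)phenyl N-isopropyl-N-(trimethylsilyl)carbamate | [Li]c1c(OCOC)cc(OCOC)cc1OC(=O)N(C(C)C)[Si](C)(C)C | intermediate (not isolated)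
6 | 3,5-bis(methoxymethoxy)-2-(trimethylsilyl)phenyl N-isopropyl-N-(trimethylsilyl)carbamate | CC(C)N(C(=O)Oc1cc(OCOC)cc(OCOC)c1[Si](C)(C)C)[Si](C)(C)C | intermediate (not isolated)
7 | 3,5-bis(methoxymethoxy)-2-(trimethylsilyl)phenyl N-isopropylcarbamate | CC(C)NC(=O)Oc1cc(OCOC)cc(OCOC)c1[Si](C)(C)C | intermediate
8 | 3,5-bis(methoxymethoxy)-2-(trimethylsilyl)phenol (present as its DBU salt) | C[Si](C)(C)c1c(O)cc(OCOC)cc1OCOC | intermediate (not isolated)
9 | 3,5-bis(methoxymethoxy)-2-(trimethylsilyl)phenyl trifluoromethanesulfonate | C[Si](C)(C)c1c(OCOC)cc(OCOC)cc1OS(=O)(=O)C(F)(F)F | intermediate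
10 | 3,4-dihydroxybenzaldehyde | O=Cc1ccc(O)c(O)c1 | starting material
11 | 3-hydroxy-4-(methoxymethoxy)benzaldehyde | COCOc1ccc(C=O)cc1O | intermediate
12 | 3-(benzyloxy)-4-(methoxymethoxy)benzaldehyde | COCOc1ccc(C=O)cc1OCc1ccccc1 | intermediate
13 | methyl benzyloxyacetate | COC(=O)COCc1ccccc1 | starting material
14 | lithium enolate of methyl benzyloxyacetate | [Li+].[O-]C(OC)=COCc1ccccc1 | intermediate (not isolated)
15 | methyl 2-(benzyloxy)-3-[3-(benzyloxy)-4-(methoxymethoxy)phenyl]-3-hydroxypropanoate (racemic syn/anti mixture, configuration not defined) | COC(=O)C(OCc1ccccc1)C(O)c1ccc(OCOC)c(OCc2ccccc2)c1 | intermediate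
16 | methyl 2-(benzyloxy)-3-[3-(benzyloxy)-4-(methoxymethoxy)phenyl]-3-oxopropanoate (racemic) | COC(=O)C(OCc1ccccc1)C(=O)c1ccc(OCOC)c(OCc2ccccc2)c1 | intermediate
17 | methyl (E)-2-(benzyloxy)-3-[3-(benzyloxy)-4-(methoxymethoxy)phenyl]-3-methoxyprop-2-enoate | CO/C(c1ccc(OCOC)c(OCc2ccccc2)c1)=C(/OCc1ccccc1)C(=O)OC | intermediate
18 | (E)-2-(benzyloxy)-3-[3-(benzyloxy)-4-(methoxymethoxy)phenyl]-3-methoxyprop-2-enoic acid | CO/C(c1ccc(OCOC)c(OCc2ccccc2)c1)=C(/OCc1ccccc1)C(=O)O | intermediate
19 | 3,5-bis(methoxymethoxy)benzyne | COCOC1=CC(OCOC)=CC#C1 | intermediate (not isolated)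
20 | cesium 2-{(E)-2-(benzyloxy)-3-[3-(benzyloxy)-4-(methoxymethoxy)phenyl]-3-methoxyprop-2-enoyl}-3,5-bis(methoxymethoxy)phenoxide | [Cs+].[O-]c1cc(OCOC)cc(OCOC)c1C(=O)/C(OCc1ccccc1)=C(\OC)c1ccc(OCOC)c(OCc2ccccc2)c1 | intermediate (not isolated)
21 | 3-(benzyloxy)-2-[3-(benzyloxy)-4-(methoxymethoxy)phenyl]-5,7-bis(methoxymethoxy)-4H-chromen-4-one | O=c1c(OCc2ccccc2)c(-c2ccc(OCOC)c(OCc3ccccc3)c2)oc2cc(OCOC)cc(OCOC)c12 | intermediate
22 | 3-(benzyloxy)-2-[3-(benzyloxy)-4-hydroxyphenyl]-5,7-dihydroxy-4H-chromen-4-one | O=c1c(OCc2ccccc2)c(-c2ccc(O)c(OCc3ccccc3)c2)oc2cc(O)cc(O)c12 | intermediate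
23 | bis(triethylammonium) 3,3'-di-O-benzylquercetin 7,4'-disulfate | CC[NH+](CC)CC.CC[NH+](CC)CC.O=c1c(OCc2ccccc2)c(-c2ccc(OS(=O)(=O)[O-])c(OCc3ccccc3)c2)oc2cc(OS(=O)(=O)[O-])cc(O)c12 | intermediate
24 | bis(triethylammonium) quercetin 7,4'-disulfate | CC[NH+](CC)CC.CC[NH+](CC)CC.O=c1c(O)c(-c2ccc(OS(=O)(=O)[O-])c(O)c2)oc2cc(OS(=O)(=O)[O-])cc(O)c12 | intermediate
25 | 3',5-dihydroxy-4',7-bis(sulfooxy)flavonol (quercetin 7,4'-bis(hydrogen sulfate)) | O=c1c(O)c(-c2ccc(OS(=O)(=O)O)c(O)c2)oc2cc(OS(=O)(=O)O)cc(O)c12 | target

**Totals**
Total step count: 15.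
Longest linear sequence: 11 steps (steps 5 to 15, from 3,4-dihydroxybenzaldehyde); the aryne branch (steps 1 to 4) joins at step 11.

**Steps most likely to fail**

1. Step 11 (proposed new method). The C4a aryl anion may be protonated before it reaches the acyl carbon, which stops the sequence at the aryl ester. Acyl transfer onto the hindered, donor-substituted acyl carbon may also be slow, and methoxide or the product phenoxide may consume the aryne. The fallback uses known chemistry, sets out from 1 and 18 and comes back at 22. Phloroglucinol 1 is exhaustively protected (NaH, excess MOMCl, DMF) to 1,3,5-tris(methoxymethoxy)benzene F1. n-BuLi in THF at 0 °C metalates the position between two MOM ethers (all three ring positions are equivalent) to give 2,4,6-tris(methoxymethoxy)phenyllithium F2. Acid 18 is coupled with N,O-dimethylhydroxylamine hydrochloride (EDC, HOBt, i-Pr2NEt) to the Weinreb amide (E)-2-(benzyloxy)-3-[3-(benzyloxy)-4-(methoxymethoxy)phenyl]-N,3-dimethoxy-N-methylprop-2-enamide F3. Addition of F2 to F3 at −78 → 0 °C should stop at the ketone (E)-2-(benzyloxy)-3-[3-(benzyloxy)-4-(methoxymethoxy)phenyl]-3-methoxy-1-[2,4,6-tris(methoxymethoxy)phenyl]prop-2-en-1-one F4. Treatment of F4 with HCl in MeOH/THF at 50 °C removes all four MOM groups, and one of the two equivalent ortho-phenols closes ring C by addition–elimination at C2 with loss of methanol, giving 22 directly, so step 12 is skipped.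

2. Step 9. Methylation may occur at carbon instead of oxygen, giving the quaternary C-methyl keto ester. The fallback sets out from 16 and comes back at 21. The alkylating agent is changed to MOMCl (i-Pr2NEt, CH2Cl2), an oxocarbenium-type electrophile that goes to the enolate oxygen, giving methyl (E)-2-(benzyloxy)-3-[3-(benzyloxy)-4-(methoxymethoxy)phenyl]-3-(methoxymethoxy)prop-2-enoate F5. Saponification as in step 10 gives (E)-2-(benzyloxy)-3-[3-(benzyloxy)-4-(methoxymethoxy)phenyl]-3-(methoxymethoxy)prop-2-enoic acid F6. F6 is used with 9 under the conditions of step 11; the leaving group at C2 is then methoxymethoxide, which breaks down to formaldehyde and methoxide, and the product is again 21.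

3. Step 3. Metalation may occur between the two MOM ethers instead of beside the carbamate, and the silyl triflate may cleave part of the MOM ethers. The fallback sets out from 2 and comes back at 9, and it replaces directed metalation by ortho-bromination and a retro-Brook shift. Amine-mediated ortho-selective bromination of 2 (NBS, cat. i-Pr2NH, CH2Cl2, −78 → 0 °C) should give 2-bromo-3,5-bis(methoxymethoxy)phenol F7. Silylation with HMDS (THF, 65 °C) gives [2-bromo-3,5-bis(methoxymethoxy)phenoxy]trimethylsilane F8. n-BuLi in THF at −78 °C effects bromine–lithium exchange, the silyl group shifts from oxygen to carbon, and the resulting lithium salt of 8 is trapped with Tf2O to give 9. Steps 2 to 4 are then not needed.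

**Further compounds**
F1 | step 11 | 1,3,5-tris(methoxymethoxy)benzene | COCOc1cc(OCOC)cc(OCOC)c1
F2 | step 11 | 2,4,6-tris(methoxymethoxy)phenyllithium | [Li]c1c(OCOC)cc(OCOC)cc1OCOC
F3 | step 11 | (E)-2-(benzyloxy)-3-[3-(benzyloxy)-4-(methoxymethoxy)phenyl]-N,3-dimethoxy-N-methylprop-2-enamide | CO/C(c1ccc(OCOC)c(OCc2ccccc2)c1)=C(/OCc1ccccc1)C(=O)N(C)OC
F4 | step 11 | (E)-2-(benzyloxy)-3-[3-(benzyloxy)-4-(methoxymethoxy)phenyl]-3-methoxy-1-[2,4,6-tris(methoxymethoxy)phenyl]prop-2-en-1-one | CO/C(c1ccc(OCOC)c(OCc2ccccc2)c1)=C(/OCc1ccccc1)C(=O)c1c(OCOC)cc(OCOC)cc1OCOC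
F5 | step 9 | methyl (E)-2-(benzyloxy)-3-[3-(benzyloxy)-4-(methoxymethoxy)phenyl]-3-(methoxymethoxy)prop-2-enoate | COCO/C(c1ccc(OCOC)c(OCc2ccccc2)c1)=C(/OCc1ccccc1)C(=O)OC
F6 | step 9 | (E)-2-(benzyloxy)-3-[3-(benzyloxy)-4-(methoxymethoxy)phenyl]-3-(methoxymethoxy)prop-2-enoic acid | COCO/C(c1ccc(OCOC)c(OCc2ccccc2)c1)=C(/OCc1ccccc1)C(=O)O
F7 | step 3 | 2-bromo-3,5-bis(methoxymethoxy)phenol | COCOc1cc(O)c(Br)c(OCOC)c1
F8 | step 3 | [2-bromo-3,5-bis(methoxymethoxy)phenoxy]trimethylsilane | COCOc1cc(O[Si](C)(C)C)c(Br)c(OCOC)c1
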